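Readings and results stem from a simulated flask on assumed constants, noise included.

**The balance.** I began from what a closed flask keeps: each part of starting material charged stands free, as target, or hidden from the readings.

| setting | spring | midnight | flask |
|---|---|---|---|
| starting material | 0.023 M | 0.023 M | 0.023 M |
| coupling partner | 3 equiv | 3 equiv | 3.00 equiv |
| protic impurity | 4.6 mM | 2.3 mM | 4.60 mM |
| temperature | 40 °C | 40 °C | 40 °C |
| remark | the very flask that is asked about, followed so far | run made earlier |  |
| time |  |  | 80 min |

spring run (percent of the starting material charged)

| time / min | target / % | starting material / % |
|---|---|---|
| 6.00 | 25.9 | 16.1 |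
| 15.0 | 28.1 | 15.4 |
| 30.0 | 26.6 | 18.1 |
| 80.0 | 26.8 | 16.0 |

midnight run (percent of the starting material charged)

| time / s | target / % | starting material / % |
|---|---|---|
| 25.0 | 46.1 | 27.4 |
| 50.0 | 42.9 | 23.9 |
| 80.0 | 37.0 | 20.5 |
| 90.0 | 36.9 | 21.3 |

(scatter of a reading: 1 percentage point)

- east: at 80 min take out 90% of the target then present, then wait 2.5 h
- south-east: at 80 min raise the temperature by 25 K, then wait 2.5 h
- south-west: change nothing and wait 2.5 h more
- west: at 80 min add coupling partner, 50.0% of the amount charged, then wait 2.5 h

- removed target is counted in
- the earlier runs do not show what temperature does; that part of a forecast is a guess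
- additions bring no volume worth counting
- a reading of starting material is of its free form alone

1. target, in percent of the starting material first charged, at 80 min
2. the option that brings most further target ("none" if no option brings more than 2 percentage points) (east / south-east / south-west / west / none)
3. target present, with what was taken out counted in, in percent of the starting material first charged, after east
4. target present, with what was taken out counted in, in percent of the starting material first charged, after west

**The plateau.** The spring readings lay flat, so I averaged them: target 26.9%, free starting material 16.4%. Their ratio was 1.64, or ten to the power 0.215. The last midnight reading gave 1.73 with half the impurity. I assumed that the protic impurity removes its own amount of starting material, 20.0%, and that the remaining hidden part holds one coupling partner each. So I put c(coupling partner) in the spring flask at 54.4 mM, and the ratio divided by it gave 30.1 M⁻¹, the apparent equilibrium constant K.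

**The bracket.** West adds 34.5 mM, multiplying c(coupling partner) by 1.63, or ten to the power 0.212. Adding the powers gave a ratio of 2.68. My crude limits for the west flask were the present target and the sum of target and free starting material, 43.3%. Sharing that sum by the new ratio, with the hidden part frozen, lowered the top to 31.5%. For the floor, I let target and the mobile hidden part together grow in proportion to coupling partner, and took the amount of free starting material off c(coupling partner): 29.0%.

**The forecast.** It read “target and starting material look reversibly equilibrated” and gave 26.9% now, 44% after east and 36% after west, within 30% to 39%. That west value is higher than my top. Its choice was east.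

**The flask.** The flask held 27.2% of target at the asked time and reached 43.2% after east, counting what was taken out, and 29.5% after west, below my top and above my floor. The best option was south-east, gaining 25 percentage points, more than the 16 points of east.

    starting material + coupling partner ⇌ target (K = 30.0 M⁻¹, k = 2.30 M⁻¹ s⁻¹, Ea = 53.0 kJ mol⁻¹, ΔH = 12.0 kJ mol⁻¹)
    starting material + coupling partner ⇌ isomer of the product (K = 40.0 M⁻¹, k = 0.370 M⁻¹ s⁻¹, Ea = 37.0 kJ mol⁻¹, ΔH = −79.0 kJ mol⁻¹)
    starting material + protic impurity → quenched substrate (k = 7.00 M⁻¹ s⁻¹, Ea = 44.0 kJ mol⁻¹)
    (constants at 40 °C)

**Warmer neighbour.** For the flask at 80.0 min, K came to 30.0 M⁻¹. The same reckoning on the neighbour kept at 55 °C took its free starting material, 22.1%, and the part of its coupling partner left, 80.7%. It gave a higher K, 37.0 M⁻¹. That neighbour held 12.3% of isomer of the product and 45.6% of target.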